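**Strategy**

Ring atoms are numbered from the acetoxy carbon: C1 (CHOAc), C2 (CH2), C3 (CHBr), C4 (CMe2), C5 (CHCl), C6 (alkene carbon bearing C7 and C8). The bromine carbon C3 and the chlorine carbon C5 both stand β to C1, one on each side of quaternary C4, so a C1 ketone maps the six-membered ring onto symmetric, achiral 4,4-dimethylcyclohexa-2,5-dien-1-one. The route breaks that symmetry once: copper-catalysed enantioselective boryl conjugate addition to the bought dienone (with B2pin2, no earlier steps) creates the C3–B bond and the C3 stereocentre; boron is later exchanged for bromine with inversion, and the surviving enone arm takes chloride at C5 and the two-carbon chain at C6.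

Key step: step 1

Remark on numbering: positions C1–C8 in the Why lines follow the numbering above; systematic names carry their own locants.

The sense of induction of the CuCl/bisphosphine catalyst on this dienone is to be assigned in a pilot run (oxidation of 3 and Mosher ester analysis); the ligand antipode that delivers (S)-3 is the one used.

**Route**

Step 1
Reactants: 1 4,4-dimethylcyclohexa-2,5-dien-1-one; 2 bis(pinacolato)diboron
Product: 3 (5S)-4,4-dimethyl-5-(4,4,5,5-tetramethyl-1,3,2-dioxaborolan-2-yl)cyclohex-2-en-1-one (boron on the ring face opposite to the final bromine)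
Conditions: CuCl (5 mol %), QuinoxP* [2,3-bis(tert-butylmethylphosphino)quinoxaline] (6 mol %, the antipode that delivers 3), NaOtBu (8 mol %), 1 (1.2 equiv), 2 (1.0 equiv), MeOH (2 equiv), THF, –20 °C
Reagents that add atoms: none
Why: NaOtBu converts CuCl and the bisphosphine into L*Cu–OtBu, which undergoes σ-bond metathesis with B2pin2 to give the nucleophilic boryl complex L*Cu–Bpin; this adds syn across one C=C of 1 with boron going to the β-carbon C3, and methanol protonates the resulting copper enolate, releasing 3 and L*Cu–OMe, which B2pin2 re-borylates. The closest known reaction type is the copper-catalysed enantioselective β-borylation of cyclic enones and of 4,4-disubstituted cyclohexadienones with an alcohol additive. No ring is closed and no skeletal bond is made; only the C3–B bond forms. The single new stereocentre, C3, is controlled by the chiral ligand on copper, which chooses between the enantiotopic faces of the flat dienone; the two enone arms are interchanged by the twofold axis through C1 and C4, so attack on either arm from the favoured face gives the same enantiomer and no regiochemical question arises. The step needs mono- over bis-borylation and 1,4- over 1,2-addition: the cross-conjugated dienone is a better acceptor than the enone left in 3, B2pin2 is limiting at low temperature, and the soft copper boryl reagent does not attack the carbonyl. Boron is placed on the face opposite to the final bromine because step 4 inverts C3.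

Step 2
Reactants: 3
Product: 4 (1R,5S)-4,4-dimethyl-5-(4,4,5,5-tetramethyl-1,3,2-dioxaborolan-2-yl)cyclohex-2-en-1-ol (hydroxyl cis to boron)
Conditions: NaBH4, CeCl3·7H2O, MeOH, –78 °C
Reagents that add atoms: none
Why: Luche reduction is 1,2-selective for enones and should deliver hydride to the ring face anti to the C3 boryl group, as in the reduction of 5-substituted cyclohexenones to their cis alcohols, so the temporary C1 carbinol is expected mainly cis to boron (1R), which lets both groups sit equatorial in step 4, while any trans epimer converges again at ketone 9.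

Step 3
Reactants: 4
Product: 5 {[(1R,5S)-4,4-dimethyl-5-(4,4,5,5-tetramethyl-1,3,2-dioxaborolan-2-yl)cyclohex-2-en-1-yl]oxy}triethylsilane
Conditions: TESCl, imidazole, CH2Cl2, 0 °C to rt
Reagents that add atoms: chlorotriethylsilane, CC[Si](Cl)(CC)CC
Why: Standard silylation of a secondary allylic alcohol; the triethylsilyl ether shields the hydroxyl from the aryllithium, prevents alkoxide-to-boron chelation, and is labile enough to be removed by dilute acid at the end of the next step, with no stereocentre touched.

Step 4
Reactants: 5
Product: 8 (1R,5R)-5-bromo-4,4-dimethylcyclohex-2-en-1-ol, via lithium aryl boronate 6 (not isolated), via bromo triethylsilyl ether 7 (not isolated)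
Conditions: 1-bromo-3,5-bis(trifluoromethyl)benzene (1.3 equiv), n-BuLi (1.25 equiv), THF, –78 °C; add 5, –78 °C; NBS (1.5 equiv), THF, –78 °C; aq Na2S2O3 at –78 °C; crude 7: 1 M aq HCl, THF, 0 °C
Reagents that add atoms: N-bromosuccinimide, O=C1CCC(=O)N1Br
Why: Stereoinvertive halodeboronation through an aryl boronate complex: the electron-poor aryllithium adds to boron to give ate complex 6, whose C3–B bond is attacked at carbon by NBS from the side opposite to boron (SE2 with inversion), so C3 becomes (R) with bromine trans to the C1 oxygen; with boronate and silyloxy groups both equatorial the electrophile crosses the ring face that carries only the axial C1–H, clear of both C4 methyl groups, the bis(trifluoromethyl)phenyl group suppresses aryl bromination and electron transfer, and dilute acid then cleaves the silyl ether of 7 to give 8.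

Step 5
Reactants: 8
Product: 9 (5R)-5-bromo-4,4-dimethylcyclohex-2-en-1-one
Conditions: Dess–Martin periodinane, CH2Cl2, 0 °C to rt; aq Na2S2O3 work-up without base
Reagents that add atoms: none
Why: Dess–Martin oxidation of a secondary allylic alcohol under non-basic conditions returns the C1 carbonyl without E1cB loss of the β-bromide; the temporary C1 centre is erased and C3 is not involved.

Step 6
Reactants: 9; 10 (tert-butyldimethylsilyloxy)acetaldehyde
Product: 12 (3R,5R)-5-bromo-2-[2-(tert-butyldimethylsilyloxy)-1-hydroxyethyl]-3-chloro-4,4-dimethylcyclohexan-1-one (epimers at ring C2 and at the carbinol carbon), via trichlorotitanium enolate 11 (not isolated)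
Conditions: 9 + 10 (1.3 equiv), TiCl4 (1.3 equiv), CH2Cl2, –78 to –40 °C; cold sat. aq NH4Cl; used crude
Reagents that add atoms: titanium tetrachloride, Cl[Ti](Cl)(Cl)Cl
Why: Titanium tetrachloride halo-aldol (chloro-aldol) reaction of a cyclic enone: chloride passes from titanium to the β-carbon C5 to give enolate 11, which adds through C6 to the titanium-activated aldehyde; chloride should enter C5 along the stereoelectronically preferred axial line on the face anti to the C3 bromine (the trans-3,5 pattern of conjugate additions to 5-substituted cyclohexenones), fixing C5 as (R), while the C6 and C7 centres form without control and are removed in step 7.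

Step 7
Reactants: 12
Product: 13 (2Z,3R,5R)-5-bromo-2-[2-(tert-butyldimethylsilyloxy)ethylidene]-3-chloro-4,4-dimethylcyclohexan-1-one (CH2OTBS cis to the CHCl carbon, trans to the carbonyl carbon)
Conditions: Martin sulfurane Ph2S[OC(CF3)2Ph]2 (1.5 equiv), CH2Cl2, 0 °C to rt
Reagents that add atoms: none
Why: Martin sulfurane dehydration of a β-hydroxy ketone: the C7 alkoxysulfonium is expelled as the acidic C6–H is removed, under neutral conditions that avoid amine-induced loss of HCl or HBr, and the alkene should take the favoured geometry with C8 turned away from the carbonyl oxygen and towards C5, whose chlorine goes axial to relieve allylic strain (geometry to be checked by NOE).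

Step 8
Reactants: 13
Product: 14 (1S,2Z,3R,5R)-5-bromo-2-[2-(tert-butyldimethylsilyloxy)ethylidene]-3-chloro-4,4-dimethylcyclohexan-1-ol (hydroxyl cis to bromine, trans to chlorine)
Conditions: (R)-2-methyl-CBS-oxazaborolidine [(3aR)-1-methyl-3,3-diphenyltetrahydro-1H,3H-pyrrolo[1,2-c][1,3,2]oxazaborole] (0.3 equiv), BH3·SMe2 (0.8 equiv), THF, –30 °C; MeOH quench
Reagents that add atoms: none
Why: Corey–Bakshi–Shibata reduction: the oxazaborolidine–borane complex binds the carbonyl on the side of the smaller α-carbon C2 and, with the (R) catalyst, should deliver hydride to the face that gives the (1S) equatorial carbinol when the fully substituted alkene carbon C6 acts as the large group; reagent control is chosen because the axial C5 chlorine lies on the face from which hydride must arrive.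

Step 9
Reactants: 14
Product: 15 (1S,2Z,3R,5R)-5-bromo-2-[2-(tert-butyldimethylsilyloxy)ethylidene]-3-chloro-4,4-dimethylcyclohexyl acetate
Conditions: Ac2O, pyridine, DMAP (cat.), CH2Cl2, 0 °C
Reagents that add atoms: acetic anhydride, CC(=O)OC(C)=O
Why: DMAP-catalysed acylation of a secondary allylic alcohol proceeds with retention at C1, and with no ring carbonyl left the neopentyl bromide and the allylic chloride are inert to pyridine at 0 °C.

Step 10
Reactants: 15
Product: 16 (1S,2Z,3R,5R)-5-bromo-2-(2-bromoethylidene)-3-chloro-4,4-dimethylcyclohexyl acetate (target)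
Conditions: Ph3PBr2 (1.3 equiv), CH2Cl2, 0 °C to rt
Reagents that add atoms: dibromotriphenylphosphorane, BrP(Br)(c1ccccc1)(c1ccccc1)c1ccccc1
Why: Direct conversion of a primary silyl ether into a bromide with Ph3PBr2: oxygen is transferred to phosphorus, bromide removes the silyl group and then displaces the oxyphosphonium at primary C8 by SN2, and SN2' attack is blocked because C6 is fully substituted, so the alkene geometry and the three ring stereocentres are untouched.

**Compound list**

1 | 4,4-dimethylcyclohexa-2,5-dien-1-one | CC1(C)C=CC(=O)C=C1 | starting material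
2 | bis(pinacolato)diboron | CC1(C)OB(OC1(C)C)B1OC(C)(C)C(C)(C)O1 | starting material
3 | (5S)-4,4-dimethyl-5-(4,4,5,5-tetramethyl-1,3,2-dioxaborolan-2-yl)cyclohex-2-en-1-one | O=C1C[C@H](B2OC(C)(C)C(C)(C)O2)C(C)(C)C=C1 | intermediate
4 | (1R,5S)-4,4-dimethyl-5-(4,4,5,5-tetramethyl-1,3,2-dioxaborolan-2-yl)cyclohex-2-en-1-ol | O[C@@H]1C[C@H](B2OC(C)(C)C(C)(C)O2)C(C)(C)C=C1 | intermediate
5 | {[(1R,5S)-4,4-dimethyl-5-(4,4,5,5-tetramethyl-1,3,2-dioxaborolan-2-yl)cyclohex-2-en-1-yl]oxy}triethylsilane | CC[Si](CC)(CC)O[C@@H]1C[C@H](B2OC(C)(C)C(C)(C)O2)C(C)(C)C=C1 | intermediate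
6 | lithium [3,5-bis(trifluoromethyl)phenyl][(1S,5R)-2,2-dimethyl-5-(triethylsilyloxy)cyclohex-3-en-1-yl](pinacolato)borate | [Li+].CC[Si](CC)(CC)O[C@@H]1C[C@H]([B-]2(OC(C)(C)C(C)(C)O2)c2cc(cc(c2)C(F)(F)F)C(F)(F)F)C(C)(C)C=C1 | intermediate (not isolated)
7 | {[(1R,5R)-5-bromo-4,4-dimethylcyclohex-2-en-1-yl]oxy}triethylsilane | CC[Si](CC)(CC)O[C@@H]1C[C@@H](Br)C(C)(C)C=C1 | intermediate (not isolated)
8 | (1R,5R)-5-bromo-4,4-dimethylcyclohex-2-en-1-ol | O[C@@H]1C[C@@H](Br)C(C)(C)C=C1 | intermediate
9 | (5R)-5-bromo-4,4-dimethylcyclohex-2-en-1-one | O=C1C[C@@H](Br)C(C)(C)C=C1 | intermediate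
10 | (tert-butyldimethylsilyloxy)acetaldehyde | O=CCO[Si](C)(C)C(C)(C)C | starting material
11 | trichlorotitanium (3R,5R)-5-bromo-3-chloro-4,4-dimethylcyclohex-1-en-1-olate | Cl[Ti](Cl)(Cl)OC1=C[C@@H](Cl)C(C)(C)[C@H](Br)C1 | intermediate (not isolated)
12 | (3R,5R)-5-bromo-2-[2-(tert-butyldimethylsilyloxy)-1-hydroxyethyl]-3-chloro-4,4-dimethylcyclohexan-1-one (ring C2 and carbinol carbon undefined) | O=C1C[C@@H](Br)C(C)(C)[C@H](Cl)C1C(O)CO[Si](C)(C)C(C)(C)C | intermediate
13 | (2Z,3R,5R)-5-bromo-2-[2-(tert-butyldimethylsilyloxy)ethylidene]-3-chloro-4,4-dimethylcyclohexan-1-one | O=C1C[C@@H](Br)C(C)(C)[C@H](Cl)/C1=C\CO[Si](C)(C)C(C)(C)C | intermediate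
14 | (1S,2Z,3R,5R)-5-bromo-2-[2-(tert-butyldimethylsilyloxy)ethylidene]-3-chloro-4,4-dimethylcyclohexan-1-ol | O[C@H]1C[C@@H](Br)C(C)(C)[C@H](Cl)/C1=C\CO[Si](C)(C)C(C)(C)C | intermediate
15 | (1S,2Z,3R,5R)-5-bromo-2-[2-(tert-butyldimethylsilyloxy)ethylidene]-3-chloro-4,4-dimethylcyclohexyl acetate | CC(=O)O[C@H]1C[C@@H](Br)C(C)(C)[C@H](Cl)/C1=C\CO[Si](C)(C)C(C)(C)C | intermediate
16 | (1S,2Z,3R,5R)-5-bromo-2-(2-bromoethylidene)-3-chloro-4,4-dimethylcyclohexyl acetate | CC(=O)O[C@H]1C[C@@H](Br)C(C)(C)[C@H](Cl)/C1=C\CBr | target

**Step count and risks**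

Total steps: 10. Longest linear sequence: 10 steps (1 to 16); 2 and 10 are bought and enter at steps 1 and 6.

Steps most likely to fail:

1. Step 4 (bromodeboronation). The bromine electrophile may reach the neopentyl carbon C3 too slowly, so that electron transfer from the boronate or simple return of the boronic ester outruns the invertive substitution and stereospecificity or conversion is lost. Fallback, from 4 back to 8, with step 3 skipped: diastereomerically pure 4 is treated with KHF2 in aqueous methanol to give potassium trifluoro[(1S,5R)-5-hydroxy-2,2-dimethylcyclohex-3-en-1-yl]borate F1. F1 is then oxidised by one electron with an excited acridinium photocatalyst (9-mesityl-10-methylacridinium perchlorate, blue light, MeCN) in the presence of excess BrCCl3 as bromine-atom donor. The secondary C3 radical should be capped on its axial face, anti to the axial C4 methyl and syn only to the axial C1–H of the half-chair with equatorial hydroxyl. That places bromine trans to the hydroxyl, the same diastereomer 8 that the polar inversion gives, now under substrate control; the high BrCCl3 concentration is meant to outpace homoallyl radical rearrangement.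

2. Step 6 (chloro-aldol). The titanium aldolate may revert by retro-aldol or shed HCl during the quench, and the Lewis acid may strip or chelate the α-silyloxy aldehyde. Fallback, from 9 back to 13, replacing steps 6 and 7: commercial 2-(phenylsulfanyl)ethanol is silylated (TBSCl, imidazole) to tert-butyldimethyl[2-(phenylsulfanyl)ethoxy]silane F2, which NCS chlorinates next to sulfur to give tert-butyl[2-chloro-2-(phenylsulfanyl)ethoxy]dimethylsilane F3. Enolate 11 is generated from 9 and TiCl4 as before and captures the thionium ion released from F3 in an irreversible Lewis-acid phenylthioalkylation. This gives (3R,5R)-5-bromo-2-[2-(tert-butyldimethylsilyloxy)-1-(phenylsulfanyl)ethyl]-3-chloro-4,4-dimethylcyclohexan-1-one F4. mCPBA at –78 °C oxidises F4 to the sulfoxide (3R,5R)-5-bromo-2-[2-(tert-butyldimethylsilyloxy)-1-(phenylsulfinyl)ethyl]-3-chloro-4,4-dimethylcyclohexan-1-one F5. Warming F5 in toluene effects thermal syn-elimination towards the acidic C6–H and away from the oxygen-bearing C8, giving 13 without any base.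

3. Step 8 (C1 reduction). Facial selectivity may be poor because the catalyst must deliver hydride past the axial C5 chlorine, so reagent and substrate preferences may oppose each other. Fallback, from 13 back to 15, with step 9 skipped: 13 is reduced from the open face with the antipodal (S)-2-methyl-CBS-oxazaborolidine and BH3·SMe2, where both preferences agree, to give the axial C1 epimer (1R,2Z,3R,5R)-5-bromo-2-[2-(tert-butyldimethylsilyloxy)ethylidene]-3-chloro-4,4-dimethylcyclohexan-1-ol F6. Mitsunobu esterification of F6 with acetic acid (PPh3, DIAD, toluene, 0 °C) displaces the axial oxyphosphonium by SN2 with inversion and gives acetate 15 directly.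

**Further compounds**

F1 | step 4 | potassium trifluoro[(1S,5R)-5-hydroxy-2,2-dimethylcyclohex-3-en-1-yl]borate | [K+].O[C@@H]1C[C@H]([B-](F)(F)F)C(C)(C)C=C1
F2 | step 6 | tert-butyldimethyl[2-(phenylsulfanyl)ethoxy]silane | CC(C)(C)[Si](C)(C)OCCSc1ccccc1
F3 | step 6 | tert-butyl[2-chloro-2-(phenylsulfanyl)ethoxy]dimethylsilane (racemic) | CC(C)(C)[Si](C)(C)OCC(Cl)Sc1ccccc1
F4 | step 6 | (3R,5R)-5-bromo-2-[2-(tert-butyldimethylsilyloxy)-1-(phenylsulfanyl)ethyl]-3-chloro-4,4-dimethylcyclohexan-1-one | O=C1C[C@@H](Br)C(C)(C)[C@H](Cl)C1C(CO[Si](C)(C)C(C)(C)C)Sc1ccccc1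
F5 | step 6 | (3R,5R)-5-bromo-2-[2-(tert-butyldimethylsilyloxy)-1-(phenylsulfinyl)ethyl]-3-chloro-4,4-dimethylcyclohexan-1-one | O=C1C[C@@H](Br)C(C)(C)[C@H](Cl)C1C(CO[Si](C)(C)C(C)(C)C)S(=O)c1ccccc1
F6 | step 8 | (1R,2Z,3R,5R)-5-bromo-2-[2-(tert-butyldimethylsilyloxy)ethylidene]-3-chloro-4,4-dimethylcyclohexan-1-ol | O[C@@H]1C[C@@H](Br)C(C)(C)[C@H](Cl)/C1=C\CO[Si](C)(C)C(C)(C)C
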